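You want J, and the question is how fast it is being made at the moment 5.0% of G has gone, which I call the mark.

G 1.0 M; Z 0.0200 M; X 0.5 mol%

    X → E (k1 = 0.035 /s)
    D → E + J (k2 = 210 /s)
    G + E ⇌ G.E (K3 = 0.87 /M, k3 = 47 /M/s)
    G.E ⇌ D (K4 = 7.0, k4 = 430 /s)
    G + Z → G.Z (k5 = 3.1 /M/s)

* the form that holds most of the catalyst when 5.0% of the G are converted (E / X / D / G.E)
* its share of the catalyst then
* factor on the rate of making J when 5.0% of the G are converted if X is charged twice over
* factor on the rate when 5.0% of the G are converted if X is charged at 0.1 mol% instead

Start with a ledger of G up to the mark, a sum of 0.0500 M. The first entry is G.Z, where each Z takes one G, so 0.0200 M is booked there. What remains I call the debt n, the G that has to pass through the catalyst by the mark: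

n = 0.0300 M

G.E and D also hold a little G, but they are forms of the catalyst, whose whole charge is 0.00500 M, and I leave that small entry out.

Now see how fast the debt is paid. In the working round at 0.950 M of G, a balance on each form puts G.E to D at 0.631 and E to D at 5.47. D makes J at 210 /s per D, so the turnover frequency of working catalyst is

T = 29.6 /s

Working catalyst grows from X at about c_X · k_X · t, with k_X = 0.035 /s. Summing the turnovers gives n = 0.5 · T · k_X · c_X · t squared, hence

t = 3.40 s

r = √(2 · T · k_X · c_X · n) = 0.0176 M/s

Z's time constant of 0.323 s is shorter than t, so I book its entry whole by the mark. X then keeps 88.8% of the catalyst. In logarithms,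

log r = 0.5 · log c_X + 0.5 · log(2 · T · k_X · n)

The slope of 0.5 gives me 1.41 for the doubled charge and 0.447 for 0.1 mol%.

The forecast says X at 88.6%, with factors 1.43 and 0.43, which sit slightly off mine. Its ground is that “the rate at that point scales roughly as the square root of the loading”.

The simulation of this flask gives X at 88.6%, with factors 1.43 and 0.426, and a rate of 0.0168 M/s at 3.45 s.

The step from G + Z to G.Z holds this flask's rate at the mark down, because it pays 0.0200 M of the 0.0500 M and so shortens the time the catalyst has had to grow. Remove that step and the debt becomes the full 0.0500 M, so the root gives a factor of 1.29 on the rate. The same flask run without that step reaches 1.27 times the actual rate.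

The constants used here were chosen freely; the run is a simulation.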